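**Retrosynthetic overview**
1. 34 ⇒ 32: the C6–C7 bond is made last by an intramolecular chromium-mediated allylation of a (Z)-enal by a 3-(bromomethyl)butenolide. This one step closes the ten-membered ring, creates the α-methylene lactone and sets C6 and C7 from C8, with the side chain already in place (no metathesis of the ten-membered ring, no late α-methylenation).
2. 32 ⇒ 21 + 26 + 29: the butenolide ring comes from RCM of a 2-(bromomethyl)acrylate; the side chain is attached by primary-selective acylation of diol-enal 21.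
3. 21 ⇒ 12 + 16: a Negishi sp3–sp2 coupling of a homoallylic iodide with a (Z)-β-iodoenoate fixes the C4=C5 geometry.
4. 12 ⇒ (S)-epichlorohydrin (only source of chirality, C8) by alkynylation, ylide homologation and Zr-catalysed methylalumination/ethylene oxide (C1=C10 E); 26 ⇒ tert-butyl but-2-ynoate by hydroalumination/hydroxymethylation.
5. Ring order: five-membered lactone (butenolide) first, ten-membered carbocycle last.

Assumption: atom labels C1–C15 follow germacranolide numbering (C8 carries the lactone oxygen, C6 the free hydroxyl, C15 the acyloxymethyl carbon); compounds 1, 2, 13, 22 and 29 are taken as catalogue chemicals.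

**Fragment A (C1–C3, C7–C10, C14)**

Step 1
Reactants: 1 ethynyltrimethylsilane; 2 (S)-epichlorohydrin
Product: 4 (2S)-1-chloro-5-(trimethylsilyl)pent-4-yn-2-ol, via lithium (trimethylsilyl)acetylide 3 (not isolated)
Conditions: n-BuLi, THF, −78 °C; BF3·OEt2; then 2, −78 °C; H2O
Reagents that add atoms: none
Why: Yamaguchi–Hirao BF3-promoted opening of the epoxide at its CH2 terminus by the lithium acetylide leaves the carbinol stereocentre (future C8) untouched.

Step 2
Reactants: 4 (2S)-1-chloro-5-(trimethylsilyl)pent-4-yn-2-ol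
Product: 6 (3S)-6-(trimethylsilyl)hex-1-en-5-yn-3-ol, via epoxide 5 (not isolated)
Conditions: Me3S+ I− (4 equiv), n-BuLi (3.9 equiv), THF, −20 °C → rt; H2O
Reagents that add atoms: trimethylsulfonium iodide, C[S+](C)C.[I-]
Why: Dimethylsulfonium methylide closes the chlorohydrin to the epoxide, opens it at CH2 and the betaine eliminates dimethyl sulfide (one-carbon epoxide-to-allylic-alcohol homologation), without touching the C–O stereocentre.

Step 3
Reactants: 6 (3S)-6-(trimethylsilyl)hex-1-en-5-yn-3-ol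
Product: 7 (3S)-3-[(tert-butyldimethylsilyl)oxy]-6-(trimethylsilyl)hex-1-en-5-yne
Conditions: TBSCl, imidazole, DMF, rt
Reagents that add atoms: tert-butyldimethylsilyl chloride, CC(C)(C)[Si](C)(C)Cl
Why: Standard imidazole-mediated O-silylation of a secondary alcohol, needed to carry C8–O through the organometallic steps.

Step 4
Reactants: 7 (3S)-3-[(tert-butyldimethylsilyl)oxy]-6-(trimethylsilyl)hex-1-en-5-yne
Product: 8 (3S)-3-[(tert-butyldimethylsilyl)oxy]hex-1-en-5-yne
Conditions: K2CO3 (cat.), MeOH, rt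
Reagents that add atoms: none
Why: Methoxide-mediated protodesilylation cleaves only the alkynyl C–Si bond; the silyl ether is stable.

Step 5
Reactants: 8 (3S)-3-[(tert-butyldimethylsilyl)oxy]hex-1-en-5-yne
Product: 11 (3E,6S)-6-[(tert-butyldimethylsilyl)oxy]-4-methylocta-3,7-dien-1-ol, via alkenyl(dimethyl)alane 9 (not isolated), via lithium alkenyl(butyl)dimethylaluminate 10 (not isolated)
Conditions: AlMe3 (2.5 equiv), Cp2ZrCl2 (0.25 equiv), CH2Cl2, 0 °C → rt; evaporate, hexane; n-BuLi, 0 °C; ethylene oxide, THF, 0 °C → rt; aqueous work-up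
Reagents that add atoms: trimethylaluminium, C[Al](C)C; ethylene oxide, C1CO1
Why: Negishi zirconium-catalysed syn-methylalumination puts the methyl on the internal and aluminium on the terminal alkyne carbon, and the derived alanate opens ethylene oxide with retention, giving only the E trisubstituted C1=C10 alkene.

Step 6
Reactants: 11 (3E,6S)-6-[(tert-butyldimethylsilyl)oxy]-4-methylocta-3,7-dien-1-ol
Product: 12 tert-butyl{[(3S,5E)-8-iodo-5-methylocta-1,5-dien-3-yl]oxy}dimethylsilane
Conditions: I2, PPh3, imidazole, CH2Cl2, 0 °C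
Reagents that add atoms: iodine, [I][I]
Why: Appel-type (Garegg–Samuelsson) iodination converts the primary alcohol into the iodide by SN2 displacement of the alkoxyphosphonium.

**Fragment B (C4–C6, C15)**

Step 7
Reactants: 13 tert-butyldiphenyl(prop-2-yn-1-yloxy)silane
Product: 15 methyl 4-[(tert-butyldiphenylsilyl)oxy]but-2-ynoate, via lithium acetylide 14 (not isolated)
Conditions: n-BuLi, THF, −78 °C; ClCO2Me, −78 °C → 0 °C
Reagents that add atoms: methyl chloroformate, COC(=O)Cl
Why: C-acylation of a lithium acetylide with a chloroformate is a standard route to ynoates.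

Step 8
Reactants: 15 methyl 4-[(tert-butyldiphenylsilyl)oxy]but-2-ynoate
Product: 16 methyl (2Z)-4-[(tert-butyldiphenylsilyl)oxy]-3-iodobut-2-enoate
Conditions: NaI, AcOH, 70 °C
Reagents that add atoms: sodium iodide, [Na+].[I-]
Why: Conjugate addition of iodide followed by anti protonation (hydroiodination of an ynoate) gives the Z iodide with iodine cis to the ester, which is the geometry C4=C5 needs after coupling.

**Union and adjustment**

Step 9
Reactants: 12 tert-butyl{[(3S,5E)-8-iodo-5-methylocta-1,5-dien-3-yl]oxy}dimethylsilane; 16 methyl (2Z)-4-[(tert-butyldiphenylsilyl)oxy]-3-iodobut-2-enoate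
Product: 18 methyl (2E,6E,9S)-9-[(tert-butyldimethylsilyl)oxy]-3-{[(tert-butyldiphenylsilyl)oxy]methyl}-7-methylundeca-2,6,10-trienoate, via homoallylic zinc iodide 17 (not isolated)
Conditions: Zn dust (activated by 1,2-dibromoethane and Me3SiCl), THF, 40 °C; then 16, Pd(PPh3)4 (5 mol %), THF, rt → 45 °C
Reagents that add atoms: none
Why: Zinc insertion into the primary iodide followed by zerovalent-palladium-catalysed Negishi sp3–sp2 coupling proceeds with retention at the vinyl iodide, so the new C3–C4 bond is cis to the ester carbon (C6).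

Step 10
Reactants: 18 methyl (2E,6E,9S)-9-[(tert-butyldimethylsilyl)oxy]-3-{[(tert-butyldiphenylsilyl)oxy]methyl}-7-methylundeca-2,6,10-trienoate
Product: 19 (2E,6E,9S)-9-[(tert-butyldimethylsilyl)oxy]-3-{[(tert-butyldiphenylsilyl)oxy]methyl}-7-methylundeca-2,6,10-trien-1-ol
Conditions: i-Bu2AlH (2.5 equiv), CH2Cl2, −78 °C; aqueous Rochelle salt
Reagents that add atoms: none
Why: 1,2-Hydride reduction of the enoate gives the allylic alcohol without touching alkene geometry or silyl ethers.

Step 11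
Reactants: 19 (2E,6E,9S)-9-[(tert-butyldimethylsilyl)oxy]-3-{[(tert-butyldiphenylsilyl)oxy]methyl}-7-methylundeca-2,6,10-trien-1-ol
Product: 20 (2E,6E,9S)-9-[(tert-butyldimethylsilyl)oxy]-3-{[(tert-butyldiphenylsilyl)oxy]methyl}-7-methylundeca-2,6,10-trienal
Conditions: MnO2 (20 equiv), CH2Cl2, rt
Reagents that add atoms: none
Why: Neutral MnO2 allylic oxidation gives the enal without isomerising the trisubstituted double bond (as in nerol to neral).

Step 12
Reactants: 20 (2E,6E,9S)-9-[(tert-butyldimethylsilyl)oxy]-3-{[(tert-butyldiphenylsilyl)oxy]methyl}-7-methylundeca-2,6,10-trienal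
Product: 21 (2E,6E,9S)-9-hydroxy-3-(hydroxymethyl)-7-methylundeca-2,6,10-trienal
Conditions: TBAF, AcOH (1:1), THF, 0 °C → rt
Reagents that add atoms: none
Why: Acetic-acid-buffered fluoride cleaves both silyl ethers while the enal is spared base-induced isomerisation; the freed C15 hydroxyl is trans to the formyl group and cannot form a lactol.

**Side-chain acid**

Step 13
Reactants: 22 tert-butyl but-2-ynoate
Product: 24 tert-butyl (2Z)-2-(hydroxymethyl)but-2-enoate, via α-aluminated enoate 23 (not isolated)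
Conditions: i-Bu2AlH, N-methylmorpholine N-oxide (additive), THF, 0 °C; then HCHO (gas from cracked paraformaldehyde), −78 °C → rt; H2O
Reagents that add atoms: formaldehyde, C=O
Why: Conjugate syn-hydroalumination of the ynoate puts hydrogen on Cβ and aluminium on Cα, and aldol trapping with formaldehyde at Cα with retention (vinylalumination) leaves the β-methyl cis to the ester, i.e. the Z (sarracinate) geometry.

Step 14
Reactants: 24 tert-butyl (2Z)-2-(hydroxymethyl)but-2-enoate
Product: 25 tert-butyl (2Z)-2-(acetoxymethyl)but-2-enoate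
Conditions: Ac2O, pyridine, CH2Cl2, 0 °C → rt
Reagents that add atoms: acetic anhydride, CC(=O)OC(C)=O
Why: Simple O-acetylation of a primary allylic alcohol, run without a nucleophilic catalyst so that no SN2′ scrambling of the allylic acetate occurs.

Step 15
Reactants: 25 tert-butyl (2Z)-2-(acetoxymethyl)but-2-enoate
Product: 26 (2Z)-2-(acetoxymethyl)but-2-enoic acid
Conditions: CF3CO2H/CH2Cl2 (1:4), 0 °C → rt
Reagents that add atoms: none
Why: Acidolysis of the tert-butyl ester (loss of 2-methylpropene) frees the acid under conditions that touch neither the acetate nor the alkene geometry.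

**Esters, butenolide, ring closure**

Step 16
Reactants: 21 (2E,6E,9S)-9-hydroxy-3-(hydroxymethyl)-7-methylundeca-2,6,10-trienal; 26 (2Z)-2-(acetoxymethyl)but-2-enoic acid
Product: 28 (2E)-2-[(3E,6S)-6-hydroxy-4-methylocta-3,7-dien-1-yl]-4-oxobut-2-en-1-yl (2Z)-2-(acetoxymethyl)but-2-enoate, via acid chloride 27 (not isolated)
Conditions: 26, 1-chloro-N,N,2-trimethylprop-1-en-1-amine, CH2Cl2, 0 °C; then 21, 2,6-lutidine, CH2Cl2, −40 → 0 °C (1.05 equiv of 27)
Reagents that add atoms: none
Why: The acid chloride is formed under neutral conditions and acylates the unhindered primary allylic hydroxyl much faster than the secondary one, with a hindered base and no nucleophilic catalyst so the Z enoate and its allylic acetate are not isomerised.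

Step 17
Reactants: 29 2-(bromomethyl)prop-2-enoic acid
Product: 30 2-(bromomethyl)prop-2-enoyl chloride
Conditions: (COCl)2, DMF (cat.), CH2Cl2, 0 °C → rt; concentrate
Reagents that add atoms: oxalyl chloride, O=C(Cl)C(=O)Cl
Why: Vilsmeier-type activation with oxalyl chloride converts the acid into its chloride without touching the allylic bromide.

Step 18
Reactants: 28 (2E)-2-[(3E,6S)-6-hydroxy-4-methylocta-3,7-dien-1-yl]-4-oxobut-2-en-1-yl (2Z)-2-(acetoxymethyl)but-2-enoate; 30 2-(bromomethyl)prop-2-enoyl chloride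
Product: 31 (2E)-2-[(3E,6S)-6-{[2-(bromomethyl)prop-2-enoyl]oxy}-4-methylocta-3,7-dien-1-yl]-4-oxobut-2-en-1-yl (2Z)-2-(acetoxymethyl)but-2-enoate
Conditions: 2,6-lutidine, CH2Cl2, 0 °C → rt
Reagents that add atoms: none
Why: O-acylation of the remaining secondary allylic alcohol by a reactive acryloyl chloride, with a hindered base that does not quaternise the allylic bromide; C8 keeps its configuration.

Step 19
Reactants: 31 (2E)-2-[(3E,6S)-6-{[2-(bromomethyl)prop-2-enoyl]oxy}-4-methylocta-3,7-dien-1-yl]-4-oxobut-2-en-1-yl (2Z)-2-(acetoxymethyl)but-2-enoate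
Product: 32 (2E)-2-{(3E)-5-[(2S)-4-(bromomethyl)-5-oxo-2,5-dihydrofuran-2-yl]-4-methylpent-3-en-1-yl}-4-oxobut-2-en-1-yl (2Z)-2-(acetoxymethyl)but-2-enoate
Conditions: second-generation Grubbs catalyst RuCl2(=CHPh)(PCy3)(H2IMes) (10 mol %), CH2Cl2 (5 mM), 40 °C
Reagents that add atoms: none
Why: RCM between the terminal vinyl group and the 1,1-disubstituted acrylate gives the five-membered butenolide far faster than any reaction of the trisubstituted or conjugated alkenes, and does not involve C8.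

Step 20
Reactants: 32 (2E)-2-{(3E)-5-[(2S)-4-(bromomethyl)-5-oxo-2,5-dihydrofuran-2-yl]-4-methylpent-3-en-1-yl}-4-oxobut-2-en-1-yl (2Z)-2-(acetoxymethyl)but-2-enoate
Product: 34 [(3aS,4R,5E,9E,11aS)-4-hydroxy-10-methyl-3-methylidene-2-oxo-2,3,3a,4,7,8,11,11a-octahydrocyclodeca[b]furan-6-yl]methyl (2Z)-2-(acetoxymethyl)but-2-enoate (CNP0184624.2), via allylchromium dichloride 33 (not isolated)
Conditions: CrCl2 (10 equiv), THF (2 mM, syringe-pump addition of 32), rt; H2O
Reagents that add atoms: none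
Why: Divalent chromium converts the allylic bromide into a 2-carbonyl-substituted allylchromium that adds to the tethered enal through its γ-carbon (intramolecular Nozaki–Hiyama/Barbier allylation); bonding at C7 trans to the C8–C9 bond gives the trans-fused lactone (7S), and a chair Zimmerman–Traxler transition state with the E-locked butenolide double bond and an equatorial aldehyde substituent gives 6R.

**Compound list**
1 | ethynyltrimethylsilane | C#C[Si](C)(C)C | starting material
2 | (S)-epichlorohydrin | ClC[C@@H]1CO1 | starting material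
3 | lithium (trimethylsilyl)acetylide | [Li]C#C[Si](C)(C)C | intermediate
4 | (2S)-1-chloro-5-(trimethylsilyl)pent-4-yn-2-ol | ClC[C@@H](O)CC#C[Si](C)(C)C | intermediate
5 | (2S)-2-[3-(trimethylsilyl)prop-2-yn-1-yl]oxirane | C1[C@@H](O1)CC#C[Si](C)(C)C | intermediate
6 | (3S)-6-(trimethylsilyl)hex-1-en-5-yn-3-ol | C=C[C@@H](O)CC#C[Si](C)(C)C | intermediate
7 | (3S)-3-[(tert-butyldimethylsilyl)oxy]-6-(trimethylsilyl)hex-1-en-5-yne | C=C[C@@H](O[Si](C)(C)C(C)(C)C)CC#C[Si](C)(C)C | intermediate
8 | (3S)-3-[(tert-butyldimethylsilyl)oxy]hex-1-en-5-yne | C=C[C@@H](O[Si](C)(C)C(C)(C)C)CC#C | intermediate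
9 | [(1E,4S)-4-[(tert-butyldimethylsilyl)oxy]-2-methylhexa-1,5-dien-1-yl]dimethylalumane | C[Al](C)/C=C(C)/C[C@H](O[Si](C)(C)C(C)(C)C)C=C | intermediate
10 | lithium butyl[(1E,4S)-4-[(tert-butyldimethylsilyl)oxy]-2-methylhexa-1,5-dien-1-yl]dimethylaluminate | [Li+].CCCC[Al-](C)(C)/C=C(C)/C[C@H](O[Si](C)(C)C(C)(C)C)C=C | intermediate
11 | (3E,6S)-6-[(tert-butyldimethylsilyl)oxy]-4-methylocta-3,7-dien-1-ol | OCC/C=C(C)/C[C@H](O[Si](C)(C)C(C)(C)C)C=C | intermediate
12 | tert-butyl{[(3S,5E)-8-iodo-5-methylocta-1,5-dien-3-yl]oxy}dimethylsilane | ICC/C=C(C)/C[C@H](O[Si](C)(C)C(C)(C)C)C=C | intermediate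
13 | tert-butyldiphenyl(prop-2-yn-1-yloxy)silane | C#CCO[Si](c1ccccc1)(c1ccccc1)C(C)(C)C | starting material
14 | {3-[(tert-butyldiphenylsilyl)oxy]prop-1-yn-1-yl}lithium | [Li]C#CCO[Si](c1ccccc1)(c1ccccc1)C(C)(C)C | intermediate
15 | methyl 4-[(tert-butyldiphenylsilyl)oxy]but-2-ynoate | COC(=O)C#CCO[Si](c1ccccc1)(c1ccccc1)C(C)(C)C | intermediate
16 | methyl (2Z)-4-[(tert-butyldiphenylsilyl)oxy]-3-iodobut-2-enoate | COC(=O)/C=C(\I)CO[Si](c1ccccc1)(c1ccccc1)C(C)(C)C | intermediate
17 | {(3E,6S)-6-[(tert-butyldimethylsilyl)oxy]-4-methylocta-3,7-dien-1-yl}(iodo)zinc | I[Zn]CC/C=C(C)/C[C@H](O[Si](C)(C)C(C)(C)C)C=C | intermediate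
18 | methyl (2E,6E,9S)-9-[(tert-butyldimethylsilyl)oxy]-3-{[(tert-butyldiphenylsilyl)oxy]methyl}-7-methylundeca-2,6,10-trienoate | COC(=O)/C=C(\CC/C=C(C)/C[C@H](O[Si](C)(C)C(C)(C)C)C=C)CO[Si](c1ccccc1)(c1ccccc1)C(C)(C)C | intermediate
19 | (2E,6E,9S)-9-[(tert-butyldimethylsilyl)oxy]-3-{[(tert-butyldiphenylsilyl)oxy]methyl}-7-methylundeca-2,6,10-trien-1-ol | OC/C=C(\CC/C=C(C)/C[C@H](O[Si](C)(C)C(C)(C)C)C=C)CO[Si](c1ccccc1)(c1ccccc1)C(C)(C)C | intermediate
20 | (2E,6E,9S)-9-[(tert-butyldimethylsilyl)oxy]-3-{[(tert-butyldiphenylsilyl)oxy]methyl}-7-methylundeca-2,6,10-trienal | O=C/C=C(\CC/C=C(C)/C[C@H](O[Si](C)(C)C(C)(C)C)C=C)CO[Si](c1ccccc1)(c1ccccc1)C(C)(C)C | intermediate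
21 | (2E,6E,9S)-9-hydroxy-3-(hydroxymethyl)-7-methylundeca-2,6,10-trienal | O=C/C=C(\CC/C=C(C)/C[C@H](O)C=C)CO | intermediate
22 | tert-butyl but-2-ynoate | CC#CC(=O)OC(C)(C)C | starting material
23 | tert-butyl (2E)-2-[bis(2-methylpropyl)alumanyl]but-2-enoate | C/C=C(/[Al](CC(C)C)CC(C)C)C(=O)OC(C)(C)C | intermediate
24 | tert-butyl (2Z)-2-(hydroxymethyl)but-2-enoate | C/C=C(/CO)C(=O)OC(C)(C)C | intermediate
25 | tert-butyl (2Z)-2-(acetoxymethyl)but-2-enoate | C/C=C(/COC(C)=O)C(=O)OC(C)(C)C | intermediate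
26 | (2Z)-2-(acetoxymethyl)but-2-enoic acid | C/C=C(/COC(C)=O)C(=O)O | intermediate
27 | (2Z)-2-(acetoxymethyl)but-2-enoyl chloride | C/C=C(/COC(C)=O)C(=O)Cl | intermediate
28 | (2E)-2-[(3E,6S)-6-hydroxy-4-methylocta-3,7-dien-1-yl]-4-oxobut-2-en-1-yl (2Z)-2-(acetoxymethyl)but-2-enoate | O=C/C=C(\CC/C=C(C)/C[C@H](O)C=C)COC(=O)/C(=C\C)COC(C)=O | intermediate
29 | 2-(bromomethyl)prop-2-enoic acid | C=C(CBr)C(=O)O | starting material
30 | 2-(bromomethyl)prop-2-enoyl chloride | C=C(CBr)C(=O)Cl | intermediate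
31 | (2E)-2-[(3E,6S)-6-{[2-(bromomethyl)prop-2-enoyl]oxy}-4-methylocta-3,7-dien-1-yl]-4-oxobut-2-en-1-yl (2Z)-2-(acetoxymethyl)but-2-enoate | O=C/C=C(\CC/C=C(C)/C[C@H](OC(=O)C(=C)CBr)C=C)COC(=O)/C(=C\C)COC(C)=O | intermediate
32 | (2E)-2-{(3E)-5-[(2S)-4-(bromomethyl)-5-oxo-2,5-dihydrofuran-2-yl]-4-methylpent-3-en-1-yl}-4-oxobut-2-en-1-yl (2Z)-2-(acetoxymethyl)but-2-enoate | O=C/C=C(\CC/C=C(C)/C[C@@H]1OC(=O)C(CBr)=C1)COC(=O)/C(=C\C)COC(C)=O | intermediate
33 | allylchromium dichloride from 32 (trivalent chromium on the former CH2Br carbon) | O=C/C=C(\CC/C=C(C)/C[C@@H]1OC(=O)C(C[Cr](Cl)Cl)=C1)COC(=O)/C(=C\C)COC(C)=O | intermediate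
34 | [(3aS,4R,5E,9E,11aS)-4-hydroxy-10-methyl-3-methylidene-2-oxo-2,3,3a,4,7,8,11,11a-octahydrocyclodeca[b]furan-6-yl]methyl (2Z)-2-(acetoxymethyl)but-2-enoate | C=C1C(=O)O[C@H]2C/C(C)=C/CC/C(COC(=O)/C(=C\C)COC(C)=O)=C\[C@@H](O)[C@H]12 | target

**Step count**
Total steps: 20. Longest linear sequence: 14 (steps 1–6, 9–12, 16, 18, 19, 20).

**Three steps most likely to fail, each with one fallback**

Step 20 (ring closure). The ten-membered ring may close through a boat-like transition state and give the wrong configuration at C6, or oligomerise. The fallback sets out from 32 and comes back at 34, and corrects C6 by substitution instead of relying on the ring-closing transition state. The chromium closure is accepted as it comes, giving [(3aS,4S,5E,9E,11aS)-4-hydroxy-10-methyl-3-methylidene-2-oxo-2,3,3a,4,7,8,11,11a-octahydrocyclodeca[b]furan-6-yl]methyl (2Z)-2-(acetoxymethyl)but-2-enoate F1. Mitsunobu reaction of F1 with formic acid (PPh3, DIAD, THF, 0 °C) inverts C6 and gives the O6-formate of 34 F2. KHCO3 in MeOH at 0 °C then removes the formate, which is far more labile than the acetate and enoate esters, to give 34.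

Step 19 (RCM in the presence of the allylic bromide). The bromide may degrade the ruthenium carbene or the product may not survive the reaction time. The fallback sets out from 28 and comes back at 32, and introduces the bromide only after the butenolide exists. Commercial ethyl 2-(hydroxymethyl)acrylate is silylated (TBSCl, imidazole) to ethyl 2-{[(tert-butyldimethylsilyl)oxy]methyl}prop-2-enoate F3 and saponified (LiOH, THF/H2O, then HCl) to 2-{[(tert-butyldimethylsilyl)oxy]methyl}prop-2-enoic acid F4. F4 esterifies the C8 hydroxyl of 28 (DCC, 5 mol % DMAP, CH2Cl2, 0 °C) to give the silyloxymethyl acrylate of 28 F5. The same metathesis catalyst closes F5 to the 3-(silyloxymethyl)butenolide F6, HF·pyridine frees the 3-(hydroxymethyl)butenolide F7, and CBr4/PPh3 (CH2Cl2, 0 °C) converts F7 into 32.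

Step 16 (primary-selective acylation with an isomerisation-prone acid). The acid chloride may scramble the Z enoate or lose its allylic acetate, or the selectivity between the primary and secondary hydroxyl may be poor. The fallback sets out from 21 (with 26) and comes back at 28, and activates the alcohol instead of the acid. A Mitsunobu esterification (PPh3, DIAD, THF, −20 °C, betaine preformed) lets 26 act only as a carboxylate nucleophile, so no activated acyl species is formed, and the primary allylic hydroxyl reacts much faster than the secondary one. No compound outside the list is made (F0).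

**Further compounds**
F1 | step 20 | [(3aS,4S,5E,9E,11aS)-4-hydroxy-10-methyl-3-methylidene-2-oxo-2,3,3a,4,7,8,11,11a-octahydrocyclodeca[b]furan-6-yl]methyl (2Z)-2-(acetoxymethyl)but-2-enoate (C6 epimer of 34) | C=C1C(=O)O[C@H]2C/C(C)=C/CC/C(COC(=O)/C(=C\C)COC(C)=O)=C\[C@H](O)[C@H]12
F2 | step 20 | O6-formate of 34 (all three stereocentres as in 34) | C=C1C(=O)O[C@H]2C/C(C)=C/CC/C(COC(=O)/C(=C\C)COC(C)=O)=C\[C@@H](OC=O)[C@H]12
F3 | step 19 | ethyl 2-{[(tert-butyldimethylsilyl)oxy]methyl}prop-2-enoate | CCOC(=O)C(=C)CO[Si](C)(C)C(C)(C)C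
F4 | step 19 | 2-{[(tert-butyldimethylsilyl)oxy]methyl}prop-2-enoic acid | OC(=O)C(=C)CO[Si](C)(C)C(C)(C)C
F5 | step 19 | (2E)-2-[(3E,6S)-6-{[2-({[tert-butyl(dimethyl)silyl]oxy}methyl)prop-2-enoyl]oxy}-4-methylocta-3,7-dien-1-yl]-4-oxobut-2-en-1-yl (2Z)-2-(acetoxymethyl)but-2-enoate | O=C/C=C(\CC/C=C(C)/C[C@H](OC(=O)C(=C)CO[Si](C)(C)C(C)(C)C)C=C)COC(=O)/C(=C\C)COC(C)=O
F6 | step 19 | (2E)-2-{(3E)-5-[(2S)-4-({[tert-butyl(dimethyl)silyl]oxy}methyl)-5-oxo-2,5-dihydrofuran-2-yl]-4-methylpent-3-en-1-yl}-4-oxobut-2-en-1-yl (2Z)-2-(acetoxymethyl)but-2-enoate | O=C/C=C(\CC/C=C(C)/C[C@@H]1OC(=O)C(CO[Si](C)(C)C(C)(C)C)=C1)COC(=O)/C(=C\C)COC(C)=O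
F7 | step 19 | (2E)-2-{(3E)-5-[(2S)-4-(hydroxymethyl)-5-oxo-2,5-dihydrofuran-2-yl]-4-methylpent-3-en-1-yl}-4-oxobut-2-en-1-yl (2Z)-2-(acetoxymethyl)but-2-enoate | O=C/C=C(\CC/C=C(C)/C[C@@H]1OC(=O)C(CO)=C1)COC(=O)/C(=C\C)COC(C)=O
F0 | step 16 | none | none
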